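## Plan

1. Germacrane numbering is used throughout: ring C1–C10, C14 on C10, C15 on C4, C11 (carrying C12H2O and C13H3) on C7. The enabling feature is that C10=C1–C2–C3–C4=C5 (C4=C5 being what the C4–C5 oxirane was) is a 1,5-diene inside the ring. Joining C1–C4 and C5–C10 therefore folds the ten-membered ring into a bicyclo[2.2.0]hexane (C10, C1, C2, C3, C4, C5) fused along C5–C10 to the six-membered ring C5–C10 of carvone.
2. Cuts, in order: the two acetates; both oxiranes (to a 4,7(11)-diene-12,15-diol); C9=O and the C7=C11 geometry (to a 12,9-lactone that holds C12 cis to C8); the π bonds C1=C10 and C4=C5 (back to σ bonds C1–C4 and C5–C10); the cyclobutane bonds C1–C10 and C4–C5 (to carvone and a 1-(silyloxymethyl)cyclobutene).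
3. Forward: photo-[2+2] builds the 6-4-4 tricycle; a δ-lactone is closed from C12 to O9 across the six-membered ring; heat opens the bicyclohexane and releases the ten-membered ring; the lactone is dehydrogenated (C7=C11) and reduced open; the two oxiranes are closed last, then acetylation.
4. Stereochemistry: all four centres of the target (4R,5R,7S,11R) come from D-(−)-diethyl tartrate in one double Sharpless epoxidation. They rest on alkene geometries fixed earlier: C1=C10 E and C4=C5 ring-cis from the lactone-locked cycloreversion, and C12 cis to C8 from the lactone ring.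
5. The carvone centre, the four ring-fusion centres and the CBS-set C9 carbinol are temporary control elements; all are erased before the end.

Key step: step 7

Remark 1: C11 is formed unselectively in step 5 and is carried as both epimers (no descriptor in the SMILES of 7–12) until it becomes sp2 in step 8.
Remark 2: "C4=C5 ring-cis" means C3 and C6 cis (formally E, because C15 outranks C3); the photoadduct is assumed to be the cis-anti-cis head-to-tail isomer formed anti to the isopropenyl group.

## Route

Step 1
Reactants: 1 ethyl 1-bromocyclobutane-1-carboxylate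
Product: 2 cyclobut-1-ene-1-carboxylic acid
Conditions: KOH (powdered), PhMe, reflux; then aq. HCl, 0 °C; used at once
Reagents that add atoms: potassium hydroxide, [K+].[OH-]
Why: E2 dehydrobromination of the tertiary α-bromo ester by hydroxide, with saponification in the same pot, is the classical entry to the strained conjugated cyclobutene acid.

Step 2
Reactants: 2 cyclobut-1-ene-1-carboxylic acid
Product: 3 (cyclobut-1-en-1-yl)methanol
Conditions: LiAlH4, Et2O, 0 °C to rt
Reagents that add atoms: none
Why: Hydride reduction of an α-substituted α,β-unsaturated acid is 1,2-selective under these conditions and should give the allylic alcohol with the ring alkene intact.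

Step 3
Reactants: 3 (cyclobut-1-en-1-yl)methanol
Product: 4 tert-butyl(cyclobut-1-en-1-ylmethoxy)dimethylsilane
Conditions: TBSCl, imidazole, CH2Cl2, 0 °C to rt
Reagents that add atoms: tert-butyldimethylsilyl chloride, CC(C)(C)[Si](C)(C)Cl
Why: Imidazole-mediated silylation of a primary alcohol gives a non-volatile ether that should survive irradiation, borane, oxoammonium oxidation, 190 °C, LDA and DIBAL-H.

Step 4
Reactants: 5 (R)-(−)-carvone; 4 tert-butyl(cyclobut-1-en-1-ylmethoxy)dimethylsilane
Product: 6 cis-anti-cis head-to-tail photoadduct (1S,4S,5S,7R,10R)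
Conditions: hν (Pyrex, λ > 300 nm), 4 (4 equiv), 5 (0.05 M), degassed CH2Cl2, −20 °C
Reagents that add atoms: none
Why: Triplet enone–alkene [2+2] photocycloaddition: the alkyl-substituted cyclobutene should add head-to-tail (C4 to the β-carbon C5, C1 to C10, so that no adjacent quaternary pair arises), anti to the C7 isopropenyl group and with cis-anti-cis ring fusion, which sets C1, C4, C5 and C10 relative to C7; the excess of alkene outruns the slow intramolecular cycloaddition of carvone.

Step 5
Reactants: 6 cis-anti-cis head-to-tail photoadduct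
Product: 8 (9R)-9,12-diol (1S,4S,5S,7R,9R,10R; C11 epimers), via bis-boryl intermediate 7 (not isolated)
Conditions: (S)-Me-CBS (20 mol%), BH3·SMe2 (3 equiv), THF, −20 °C to rt (ketone added slowly); then NaOH, H2O2, 0 °C
Reagents that add atoms: hydrogen peroxide, OO
Why: Corey–Bakshi–Shibata reduction, in which the catalyst tells the quaternary C10 from the C8 methylene (as tert-butyl from methyl in pinacolone), so the (S)-catalyst should set 9R (OH cis to the C7 side chain, trans to the cyclobutane); the excess borane hydroborates the 1,1-disubstituted alkene anti-Markovnikov and oxidation gives the primary alcohol.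

Step 6
Reactants: 8 (9R)-9,12-diol
Product: 11 bridged 12,9-lactone (1S,4S,5S,7R,9R,10R; C11 epimers), via hydroxy aldehyde 9 (not isolated), via lactol 10 (not isolated)
Conditions: TEMPO (20 mol%), PhI(OAc)2 (2.5 equiv), CH2Cl2, rt
Reagents that add atoms: none
Why: Oxoammonium (TEMPO/PhI(OAc)2) oxidative lactonisation of a 1,5-diol: only the primary alcohol is oxidised, the aldehyde is captured by the hindered C9–OH, which can reach it because the two groups are cis and become 1,3-diaxial on the chair of the six-membered ring, and the lactol is oxidised again.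

Step 7
Reactants: 11 bridged 12,9-lactone
Product: 12 (7R,9R)-15-(tert-butyldimethylsilyloxy)germacra-1(10),4-dien-12,9-olide (C1=C10 E; C4=C5 ring-cis; C11 epimers)
Conditions: degassed PhMe (0.01 M), sealed base-washed tube, 190 °C, about 1 h, stopped as soon as 11 is consumed
Reagents that add atoms: none
Why: Thermal [σ2s+σ2a] cycloreversion of the bicyclo[2.2.0]hexane (C10, C1, C2, C3, C4, C5): the strained central C1–C4 bond homolyses to a cyclohexane-1,4-diyl, which passes through a chair and cleaves C5–C10, i.e. the first half of a chair Cope rearrangement run backwards. The closest known reaction type is the thermolysis of cis-anti-cis enone–cyclobutene photoadducts to cyclodeca-1,5-dienes. The ten-membered ring arises by ring expansion (two σ bonds of the fused 6-4-4 system become the C1=C10 and C4=C5 π bonds), not by end-to-end closure; no stereocentre is created and C1, C4, C5 and C10 are erased. The selectivity needed is E at C1=C10 together with ring-cis at C4=C5 rather than the other E,Z pair, and it depends on which of C9 and C6 is equatorial on the diyl chair. The lactone bridge holds C7–C11 and C9–O diaxial on a chair six-membered ring, which puts C1 axial and C4 equatorial on that ring and hence C9 equatorial and C6 axial on the diyl ring, so C9 should end trans to C2 and C6 cis to C3. The short heating time and the E,Z geometry of the product should hold back the onward Cope shift to the divinylcyclohexane.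

Step 8
Reactants: 12 (7R,9R)-15-(tert-butyldimethylsilyloxy)germacra-1(10),4-dien-12,9-olide
Product: 14 (9R)-15-(tert-butyldimethylsilyloxy)germacra-1(10),4,7(11)-trien-12,9-olide, via selenide 13 (not isolated)
Conditions: LDA, THF, −78 °C; PhSeBr, −78 °C; then H2O2, pyridine, CH2Cl2, 0 °C to rt
Reagents that add atoms: none
Why: Selenenylation of the lactone enolate anti to C6 should place selenium cis to H7, and selenoxide syn-elimination then gives the conjugated endocyclic alkene; inside the six-membered lactone the new C7=C11 bond can only have C12 cis to C8, and both C11 epimers converge.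

Step 9
Reactants: 14 (9R)-15-(tert-butyldimethylsilyloxy)germacra-1(10),4,7(11)-trien-12,9-olide
Product: 15 (9R)-15-(tert-butyldimethylsilyloxy)germacra-1(10),4,7(11)-triene-9,12-diol (7(11)Z)
Conditions: DIBAL-H (4 equiv), CH2Cl2, −78 to 0 °C; Rochelle salt work-up
Reagents that add atoms: none
Why: DIBAL-H reduces the α,β-unsaturated lactone 1,2 through the lactol to the diol, so the tetrasubstituted alkene stays in place with CH2OH cis to C8.

Step 10
Reactants: 15 (9R)-triene-9,12-diol
Product: 16 (9R)-12,15-bis(tert-butyldimethylsilyloxy)germacra-1(10),4,7(11)-trien-9-ol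
Conditions: TBSCl (1.1 equiv), imidazole, CH2Cl2, 0 °C
Reagents that add atoms: tert-butyldimethylsilyl chloride, CC(C)(C)[Si](C)(C)Cl
Why: Steric differentiation in silylation: the primary allylic alcohol reacts, the hindered secondary C9 carbinol stays free for the oxidation.

Step 11
Reactants: 16 (9R)-bis-silyl ether 9-ol
Product: 17 12,15-bis(tert-butyldimethylsilyloxy)germacra-1(10),4,7(11)-trien-9-one
Conditions: Dess–Martin periodinane, NaHCO3, CH2Cl2, 0 °C to rt
Reagents that add atoms: none
Why: Buffered Dess–Martin oxidation of the secondary allylic alcohol gives the E-enone without moving the β,γ-alkene; the last temporary centre (C9) is erased and the compound has no stereocentre.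

Step 12
Reactants: 17 bis-silyl ether trienone
Product: 18 12,15-dihydroxygermacra-1(10),4,7(11)-trien-9-one (1(10)E; C4=C5 ring-cis; 7(11)Z)
Conditions: HF·pyridine, pyridine, THF, 0 °C
Reagents that add atoms: none
Why: Buffered fluoride cleavage of both primary silyl ethers; no base is present that could pull the C7=C11 alkene into conjugation through the doubly activated C8.

Step 13
Reactants: 18 12,15-dihydroxy trienone
Product: 19 (4R,5R,7S,11R)-4,5:7,11-diepoxy-12,15-dihydroxygermacr-1(10)-en-9-one
Conditions: Ti(OiPr)4 (20 mol%), D-(−)-diethyl tartrate (24 mol%), t-BuOOH (4 equiv), 4 Å MS, CH2Cl2, −20 °C; non-basic work-up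
Reagents that add atoms: tert-butyl hydroperoxide, CC(C)(C)OO
Why: Katsuki–Sharpless asymmetric epoxidation of both primary allylic alcohols (the enone alkene is inert): D-(−)-tartrate, the enantiomer of the one that turns geraniol into (2S,3S)-epoxygeraniol, should give the 2R-type sense at C4 and at C11, and syn addition then gives 5R (C6 trans to C15) and 7S (C8 cis to C12).

Step 14
Reactants: 19 bis-epoxy diol
Product: 20 target, (4R,5R,7S,11R)-12,15-diacetoxy-4,5:7,11-diepoxygermacr-1(10)E-en-9-one
Conditions: Ac2O, pyridine, DMAP (cat.), CH2Cl2, 0 °C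
Reagents that add atoms: acetic anhydride, CC(=O)OC(C)=O
Why: Acetylation of two primary alcohols under mild amine catalysis; nothing basic enough is present to open the C7–C11 oxirane β to the ketone by E1cB.

## Compound list

1 | ethyl 1-bromocyclobutane-1-carboxylate | CCOC(=O)C1(Br)CCC1 | starting material
2 | cyclobut-1-ene-1-carboxylic acid | OC(=O)C1=CCC1 | intermediate
3 | (cyclobut-1-en-1-yl)methanol | OCC1=CCC1 | intermediate
4 | tert-butyl(cyclobut-1-en-1-ylmethoxy)dimethylsilane | CC(C)(C)[Si](C)(C)OCC1=CCC1 | intermediate
5 | (R)-(−)-carvone | CC(=C)[C@H]1CC(=O)C(C)=CC1 | starting material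
6 | cis-anti-cis head-to-tail photoadduct, (1S,4S,5S,7R,10R): cyclohexanone C5–C10 fused along C5–C10 to cyclobutane C10–C1–C4–C5, itself fused along C1–C4 to cyclobutane C1–C2–C3–C4; CH2OTBS on C4, CH3 on C10, isopropenyl on C7 trans to the cyclobutane | CC(=C)[C@H]1CC(=O)[C@@]2(C)[C@@H](C1)[C@]1(CO[Si](C)(C)C(C)(C)C)CC[C@@H]12 | intermediate
7 | 9-O-boryl, 12-boryl intermediate of step 5 (drawn monomeric) | CC(CB)[C@H]1C[C@@H](OB)[C@@]2(C)[C@@H](C1)[C@]1(CO[Si](C)(C)C(C)(C)C)CC[C@@H]12 | intermediate (not isolated)
8 | (1S,4S,5S,7R,9R,10R)-9,12-diol: 9-OH cis to the C7 side chain CH(CH3)CH2OH and trans to the cyclobutane; C11 epimers | CC(CO)[C@H]1C[C@@H](O)[C@@]2(C)[C@@H](C1)[C@]1(CO[Si](C)(C)C(C)(C)C)CC[C@@H]12 | intermediate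
9 | 9-hydroxy-12-aldehyde from 8 | CC(C=O)[C@H]1C[C@@H](O)[C@@]2(C)[C@@H](C1)[C@]1(CO[Si](C)(C)C(C)(C)C)CC[C@@H]12 | intermediate (not isolated)
10 | bridged lactol (C12 hemiacetal to O9) | CC1C(O)O[C@@H]2C[C@H]1C[C@@H]1[C@@]2(C)[C@H]2CC[C@@]12CO[Si](C)(C)C(C)(C)C | intermediate (not isolated)
11 | bridged δ-lactone C12(=O)–O–C9 across C7/C9 of the six-membered ring (2-oxabicyclo[3.3.1]nonan-3-one unit), (1S,4S,5S,7R,9R,10R), C11 epimers | CC1C(=O)O[C@@H]2C[C@H]1C[C@@H]1[C@@]2(C)[C@H]2CC[C@@]12CO[Si](C)(C)C(C)(C)C | intermediate
12 | (7R,9R)-15-(tert-butyldimethylsilyloxy)germacra-1(10),4-dien-12,9-olide, C1=C10 E, C4=C5 ring-cis, C11 epimers | C/C1=C\CC/C(CO[Si](C)(C)C(C)(C)C)=C\C[C@@H]2C[C@H]1OC(=O)C2C | intermediate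
13 | (7R,9R,11S)-11-phenylseleno derivative of 12, selenium cis to H7 | C/C1=C\CC/C(CO[Si](C)(C)C(C)(C)C)=C\C[C@@H]2C[C@H]1OC(=O)[C@@]2(C)[Se]c1ccccc1 | intermediate (not isolated)
14 | (9R)-15-(tert-butyldimethylsilyloxy)germacra-1(10)E,4,7(11)-trien-12,9-olide | C/C1=C\CC/C(CO[Si](C)(C)C(C)(C)C)=C\CC2=C(C)C(=O)O[C@@H]1C2 | intermediate
15 | (9R)-15-(tert-butyldimethylsilyloxy)germacra-1(10)E,4,7(11)Z-triene-9,12-diol | C/C1=C\CC/C(CO[Si](C)(C)C(C)(C)C)=C\C/C(=C(\C)CO)C[C@H]1O | intermediate
16 | (9R)-12,15-bis(tert-butyldimethylsilyloxy)germacra-1(10)E,4,7(11)Z-trien-9-ol | C/C1=C\CC/C(CO[Si](C)(C)C(C)(C)C)=C\C/C(=C(\C)CO[Si](C)(C)C(C)(C)C)C[C@H]1O | intermediate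
17 | 12,15-bis(tert-butyldimethylsilyloxy)germacra-1(10)E,4,7(11)Z-trien-9-one (no stereocentre) | C/C1=C\CC/C(CO[Si](C)(C)C(C)(C)C)=C\C/C(=C(\C)CO[Si](C)(C)C(C)(C)C)CC1=O | intermediate
18 | 12,15-dihydroxygermacra-1(10)E,4,7(11)Z-trien-9-one, C4=C5 ring-cis (no stereocentre) | C/C1=C\CC/C(CO)=C\C/C(=C(\C)CO)CC1=O | intermediate
19 | (4R,5R,7S,11R)-4,5:7,11-diepoxy-12,15-dihydroxygermacr-1(10)E-en-9-one | OC[C@]12CC/C=C(\C)C(=O)C[C@]3(C[C@H]1O2)O[C@]3(C)CO | intermediate
20 | (4R,5R,7S,11R)-12,15-diacetoxy-4,5:7,11-diepoxygermacr-1(10)E-en-9-one | CC(=O)OC[C@]12CC/C=C(\C)C(=O)C[C@]3(C[C@H]1O2)O[C@]3(C)COC(C)=O | target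

## Count and risks

Total steps: 14. Longest linear sequence: 14 steps (1 to 20); carvone 5 enters at step 4 and is 11 steps from the target.

**Risk 1, step 7.** The E/ring-cis pairing could be lost if ring opening leaks through a non-chair array, and the new 1,5-diene could undergo an onward [3,3] shift to the divinylcyclohexane while the last of 11 is still opening.

**Risk 2, step 5.** The substrate's own facial bias, or uncatalysed borane reduction, could override the catalyst and deliver hydride to the other face, giving the 9S alcohol, which cannot bridge to C12.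

**Risk 3, step 8.** Selenoxide syn-elimination could run toward the C13 methyl instead of H7, either because selenium enters trans to H7 or because the exocyclic path is faster. Fallback: accept the exocyclic isomer and move the double bond. From 12 the same selenenylation–oxidation then gives the α-methylene lactone F1. RhCl3·3H2O in ethanol (metal-hydride addition–elimination, the usual isomerisation of α-methylene lactones) carries the alkene into the ring, where only C7 offers a hydrogen, and returns to 14.

Further compounds
F1 | step 8 | (7R,9R)-15-(tert-butyldimethylsilyloxy)germacra-1(10)E,4,11(13)-trien-12,9-olide | C/C1=C\CC/C(CO[Si](C)(C)C(C)(C)C)=C\C[C@@H]2C[C@H]1OC(=O)C2=C
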